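## Analysis of the target

The target joins two oxygen heterocycles through one methylene group. Ring A is an oxolane with a 3-hydroxy-4-methoxyphenyl group at C2, a hydroxymethyl group at C3 and, at C4, a CH2 group bonded to C6 of a 2,3-dihydro-1-benzofuran (rings B and C). The dihydrobenzofuran carries a 4-hydroxy-3-methoxyphenyl group at C2, a hydroxymethyl group at C3 and a methoxy group at C4.

There are five stereocenters. The oxolane is 2R,3S,4S: aryl trans to the C3 hydroxymethyl group, which is cis to the C4 methylene. The dihydrobenzofuran is 2S,3R (trans). The two sets are separated by a CH2–arene spacer, so neither can direct the other and absolute configuration has to be brought in twice.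

Both ring C2–O bonds are benzylic ethers activated by a para oxygen, so they ionise in acid and can be hydrogenolysed. The phenols must stay masked until the end; a free 4-hydroxyphenyl group would make the dihydrobenzofuran a quinone-methide precursor. The central arene is a 3,5-dioxygenated benzyl unit and is strongly nucleophilic at both positions ortho to the methylene.

The hard points are the 3,4-cis relationship in the oxolane, the sp3–sp2 junction next to two stereocenters, and a carbon substituent placed between the two oxygens of the central arene.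

The strategy rests on two features. The C4 methylene is bonded to an arene carbon (C6 of ring B), so it can be the nucleophilic carbon of an aryl-1,3-dithiane. Oxolane C5, C4, C3 and the C3 hydroxymethyl carbon form a four-carbon chain with oxygen at both ends. That chain maps onto a butenolide whose carbonyl is the hydroxymethyl carbon, C3 the α-carbon, C4 the β-carbon and C5 the acetal carbon. C2 with its aryl group is then an aldehyde.

## Retrosynthetic reasoning

**31 ⇒ 30 ⇒ 29.** Only O–H bonds are cut: two aryl benzyl ethers (hydrogenolysis) and one silyl ether. Free phenols would not survive the organolithium and hydride steps. The forward steps must leave the two cyclic benzylic C–O bonds intact, which is why the alkyl hydroxyl is silylated and only fast-cleaving phenolic benzyl ethers face hydrogen.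

**29 ⇒ 28.** The O1–C2 bond of the oxolane is cut, giving triol 28 with a benzylic carbinol. C2 carries a para-methoxyphenyl group and ionises easily, so the ring can be closed by cyclodehydration. Placing this bond last means the carbinol configuration formed earlier is irrelevant. The forward step has to close the five-membered ring through the C5 hydroxyl with the aryl group trans to the C3 substituent, and it has to do so before the central arene attacks the same cation.

**28 ⇒ 27.** The two primary alcohols are traced back to one lactone acetal. The C3 hydroxymethyl carbon becomes the lactone carbonyl and C5 becomes the acetal carbon bearing the menthyloxy group. One hydride reduction frees both carbons and releases the chiral controller 21. Because the old ring carbonyl becomes a substituent and the old substituent becomes a ring atom at C3, the trans lactone turns into the 3,4-cis oxolane.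

**27 ⇒ 26.** The two C–H bonds of the benzylic methylene are replaced by the C–S bonds of a dithiane. This group is what makes that carbon a nucleophile in the coupling.

**26 ⇒ 18 + 22 + 23.** The lactone C4–C(dithiane) bond and the lactone C3–C(carbinol) bond are cut. These are the two bonds where the three building blocks meet. Cutting at the methylene–arene bond instead would need an sp3–sp2 coupling with no element to control the adjacent stereocenters. Here the acetal center of 22 controls C4 and C4 controls C3. The forward reaction must add the anion of 18 in 1,4 fashion, anti to the menthyloxy group, and trap the enolate with 23 trans to the new substituent.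

**22 ⇒ 20 + 21, 20 ⇒ 19.** The acetal C–O bond is cut to give pseudo-acid 20 and 21; 20 comes from 19 by oxidative loss of the formyl carbon. This gives the enantiopure four-carbon unit in two steps.

**18 ⇒ 17 ⇒ 15.** The dithiane comes from aldehyde 17, and the formyl carbon from bromide 15 by halogen–metal exchange. Bromine is inert through all earlier steps and marks C6 unambiguously.

**15 ⇒ 14 ⇒ 12.** After removal of the silyl group, the O1–C2 bond of the dihydrobenzofuran is cut to give diol 12, with the phenol masked as a methoxymethyl ether. C2 is benzylic with a para oxygen, so the forward closure is an acid-promoted etherification that gives the trans ring whatever the carbinol configuration; only C3 has to be set beforehand.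

**12 ⇒ 11 ⇒ 8 + 9.** The C2–C3 bond of the dihydrobenzofuran is an aldol bond between imide 8 and aldehyde 9. Auxiliary 6 fixes the α-carbon, which becomes C3.

**8 ⇒ 5 + 6, 5 ⇒ 4 ⇒ 2 ⇒ 1.** The arylacetic acid comes from 1 by protection, metalation at the position between the two oxygens, hydroxyethylation and oxidation. Only a metalation directed by both oxygens reaches that position, and the two oxygens arrive already differentiated (methyl ether and removable acetal).

## Alternatives that were turned down

**Alternative 1: build the central arene from both halves.**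
- Disconnection: the benzene ring of the dihydrobenzofuran, including its C3a–C7a and C4–C5 bonds.
- Key step: on heating, cyclobutenone A1 (carrying the complete oxolane) opens and adds to siloxyalkyne A2 (carrying the future C3 and C2 of the dihydrobenzofuran); a second ring opening and a six-electron closure give phenol A3.
- For it: the union is very convergent, and the substitution pattern of the arene is fixed by the mechanism, with the side chain placed between the two oxygens without any directed metalation. On that point it is stronger than the chosen route.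
- Against it: the key step creates no stereocenter. A1 must already contain all three oxolane stereocenters and A2 both dihydrobenzofuran centers, one of them propargylic, and both must survive heating. A3 still needs ring closure at C2, exchange of the silyl ether for the methyl ether and removal of five protecting groups.
- Comparison: the chosen strategy starts from a purchased arene and in return creates two of the three oxolane centers in the step that joins the halves.

**Alternative 2: close the dihydrobenzofuran by carbenoid C–H insertion.**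
- Disconnection: the C2–C3 bond of the dihydrobenzofuran.
- Key step: a chiral dirhodium carboxylate turns diazo ester A4 into a carbenoid that inserts into the benzylic ether C–H; base in the same flask inverts C3 to give trans ester A5.
- For it: both ring stereocenters come from an achiral precursor by catalysis, without an auxiliary. As a way to the dihydrobenzofuran it is at least as short as the aldol sequence used here, and on that point it is as strong or stronger.
- Against it: the sense and level of induction for a carbenoid flanked by two ortho substituents are not secured, and an epimerisation is needed. More important, A5 is only one half of the target; the oxolane and the junction remain unsolved.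
- Comparison: the chosen strategy answers the junction and the oxolane, and pays with a stoichiometric but predictable auxiliary for the dihydrobenzofuran. The insertion is kept as the fallback for step 5.

**Alternative 3: radical cyclisation and arylation in one operation.**
- Disconnection: the oxolane C3–C4 bond and the methylene–arene bond.
- Key step: a nickel catalyst with a tridentate nitrogen ligand converts iodide A6 into a C3 radical that closes onto the allyl ether; the new primary radical is arylated by arylzinc A7 (available from bromide 15) to give A8, the fully protected target.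
- For it: ring formation and fragment union happen together and only deprotection remains. In step count after the union this route is clearly stronger.
- Against it: C3 and C4 are set in a flexible radical transition state. The preference for the 3,4-cis ring is only a conformational tendency, the relation to the C2 aryl group is modest, and nothing in A6 enforces either. The C2 center of A6 must also be made enantiopure beforehand.
- Comparison: the chosen strategy is four to five steps longer after the union, but a stereocenter next to each reacting carbon (the acetal carbon, then C4) dictates the outcome.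

Key step: step 13

Remark on the chemistry: the carbinol carbon formed in step 13 is carried as a mixture of both epimers through steps 14 and 15 (no descriptor in 26–28), because step 16 erases it. Compounds 1, 6, 9, 19, 21 and 23 are taken as purchasable.

Abbreviations used in names:
- ArV = 4-(benzyloxy)-3-methoxyphenyl
- ArI = 3-(benzyloxy)-4-methoxyphenyl
- Men = (1S,2R,5S)-5-methyl-2-(propan-2-yl)cyclohexyl
- TBS = tert-butyldimethylsilyl; MOM = methoxymethyl
- DHB = (2S,3R)-2-ArV-3-(TBS-oxymethyl)-4-methoxy-2,3-dihydro-1-benzofuran-6-yl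

## Route

Step 1
Reactants: 1 3-bromo-5-methoxyphenol
Product: 2 1-bromo-3-methoxy-5-(methoxymethoxy)benzene
Conditions: MOMCl, iPr2NEt, CH2Cl2, 0 °C → rt
Reagents that add atoms: chloromethyl methyl ether, COCCl
Why: O-alkylation of the phenol (Williamson type); the MOM ether masks the future ring oxygen and is a strong directing group for step 2.

Step 2
Reactants: 2 1-bromo-3-methoxy-5-(methoxymethoxy)benzene
Product: 4 2-[4-bromo-2-methoxy-6-(methoxymethoxy)phenyl]ethan-1-ol, via aryllithium 3 (not isolated)
Conditions: LiN(iPr)2 (LDA), THF, −78 °C; ethylene oxide, −78 → 0 °C; H2O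
Reagents that add atoms: oxirane (ethylene oxide), C1CO1
Why: Directed ortho-metalation: the proton between OMOM and OMe is the only one whose lithium is held by two oxygen atoms, and lithium para to bromine cannot eliminate LiBr. The aryllithium then opens the epoxide by SN2.

Step 3
Reactants: 4 2-[4-bromo-2-methoxy-6-(methoxymethoxy)phenyl]ethan-1-ol
Product: 5 [4-bromo-2-methoxy-6-(methoxymethoxy)phenyl]acetic acid
Conditions: TEMPO (cat.), PhI(OAc)2, MeCN/H2O, rt
Reagents that add atoms: water, O
Why: Oxoammonium oxidation of the primary alcohol to the aldehyde, whose hydrate is oxidised on to the acid; the medium is close to neutral, so the MOM ether and the aryl bromide are untouched.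

Step 4
Reactants: 5 [4-bromo-2-methoxy-6-(methoxymethoxy)phenyl]acetic acid; 6 (4S)-4-benzyl-1,3-oxazolidin-2-one
Product: 8 (4S)-4-benzyl-3-{[4-bromo-2-methoxy-6-(methoxymethoxy)phenyl]acetyl}-1,3-oxazolidin-2-one, via mixed pivalic anhydride 7 (not isolated)
Conditions: PivCl, Et3N, THF, −20 °C; then 6, LiCl, −20 °C → rt
Reagents that add atoms: none
Why: N-acylation of the oxazolidinone by the mixed anhydride, which reacts at the unhindered arylacetyl carbonyl; LiCl makes the oxazolidinone nucleophilic enough without a strong base.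

Step 5
Reactants: 8 (4S)-4-benzyl-3-{[4-bromo-2-methoxy-6-(methoxymethoxy)phenyl]acetyl}-1,3-oxazolidin-2-one; 9 4-(benzyloxy)-3-methoxybenzaldehyde
Product: 11 (4S)-4-benzyl-3-{(2S,3S)-3-ArV-2-[4-bromo-2-methoxy-6-(methoxymethoxy)phenyl]-3-hydroxypropanoyl}-1,3-oxazolidin-2-one, via Z-boron enolate 10 (not isolated)
Conditions: Bu2BOTf, iPr2NEt, CH2Cl2, 0 °C; 9, −78 → 0 °C; pH 7 buffer, MeOH, H2O2
Reagents that add atoms: none
Why: Evans syn aldol: the Z-boron enolate reacts through a closed chair transition state with the imide carbonyls opposed, and the aldehyde meets the enolate face away from the benzyl group, which should give the 2S,3S adduct. The 2S center becomes C3 (R) of the dihydrobenzofuran; the carbinol center is erased in step 7.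

Step 6
Reactants: 11 (4S)-4-benzyl-3-{(2S,3S)-3-ArV-2-[4-bromo-2-methoxy-6-(methoxymethoxy)phenyl]-3-hydroxypropanoyl}-1,3-oxazolidin-2-one
Product: 12 (1S,2R)-1-ArV-2-[4-bromo-2-methoxy-6-(methoxymethoxy)phenyl]propane-1,3-diol
Conditions: LiBH4, THF, MeOH (1 equiv), 0 °C
Reagents that add atoms: none
Why: Reductive cleavage of the N-acyl oxazolidinone at the exocyclic carbonyl gives the primary alcohol and returns the auxiliary; the descriptor at the α-carbon changes to R only because the priorities change.

Step 7
Reactants: 12 (1S,2R)-1-ArV-2-[4-bromo-2-methoxy-6-(methoxymethoxy)phenyl]propane-1,3-diol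
Product: 14 [(2S,3R)-2-ArV-6-bromo-4-methoxy-2,3-dihydro-1-benzofuran-3-yl]methanol, via free phenol 13 (not isolated)
Conditions: HCl (conc. aq.), MeOH/THF, 0 °C → rt
Reagents that add atoms: none
Why: Acid removes the MOM group and ionises the benzylic alcohol (cation stabilised by the para benzyloxy group); the phenol captures it in an SN1 etherification that closes the five-membered ring. The aryl group settles trans to the neighbouring hydroxymethyl group, the arrangement that forms faster and is more stable, so C2 should become S whatever the carbinol configuration; C3 is not touched.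

Step 8
Reactants: 14 [(2S,3R)-2-ArV-6-bromo-4-methoxy-2,3-dihydro-1-benzofuran-3-yl]methanol
Product: 15 (2S,3R)-2-ArV-6-bromo-3-(TBS-oxymethyl)-4-methoxy-2,3-dihydro-1-benzofuran
Conditions: TBSCl, imidazole, DMF, rt
Reagents that add atoms: tert-butyl(chloro)dimethylsilane, CC(C)(C)[Si](C)(C)Cl
Why: Silylation of the primary alcohol; the ether withstands the organolithium and hydride steps and is removed by fluoride without touching benzylic C–O bonds.

Step 9
Reactants: 15 (2S,3R)-2-ArV-6-bromo-3-(TBS-oxymethyl)-4-methoxy-2,3-dihydro-1-benzofuran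
Product: 17 (2S,3R)-2-ArV-3-(TBS-oxymethyl)-4-methoxy-2,3-dihydro-1-benzofuran-6-carbaldehyde, via aryllithium 16 (not isolated)
Conditions: n-BuLi, THF, −78 °C; DMF, −78 → 0 °C; H2O
Reagents that add atoms: N,N-dimethylformamide, CN(C)C=O
Why: Bromine–lithium exchange is faster at −78 °C than any deprotonation of the benzylic ether positions; formylation of the aryllithium with DMF follows.

Step 10
Reactants: 17 (2S,3R)-2-ArV-3-(TBS-oxymethyl)-4-methoxy-2,3-dihydro-1-benzofuran-6-carbaldehyde
Product: 18 2-DHB-1,3-dithiane
Conditions: HS(CH2)3SH, Zn(OTf)2 (cat.), CH2Cl2, rt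
Reagents that add atoms: propane-1,3-dithiol, SCCCS
Why: Lewis-acid-catalysed thioacetalisation of the aldehyde; the mild zinc catalyst is chosen so that the silyl ether and the benzylic aryl ether are not ionised.

Step 11
Reactants: 19 furan-2-carbaldehyde (furfural)
Product: 20 5-hydroxyfuran-2(5H)-one (racemic hemiacetal)
Conditions: O2, hν (visible), rose bengal (cat.), MeOH, 20 °C
Reagents that add atoms: dioxygen, O=O
Why: Singlet oxygen adds across C2/C5 of the furan ([4+2]); methanolysis of the endoperoxide expels the formyl carbon as methyl formate and leaves the pseudo-acid.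

Step 12
Reactants: 20 5-hydroxyfuran-2(5H)-one; 21 (+)-menthol [(1S,2R,5S)-5-methyl-2-(propan-2-yl)cyclohexan-1-ol]
Product: 22 (5S)-5-(Men-oxy)furan-2(5H)-one
Conditions: CSA (cat.), toluene, reflux (−H2O); crystallisation from hexanes, mother liquor re-equilibrated with CSA
Reagents that add atoms: none
Why: Acid-catalysed acetalisation of the hemiacetal. The two C5 epimers interconvert under the acid, and the 5S diastereomer is expected to be the crystalline one, so C5 is set by crystallisation-induced diastereomer enrichment.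

Step 13
Reactants: 18 2-DHB-1,3-dithiane; 22 (5S)-5-(Men-oxy)furan-2(5H)-one; 23 3-(benzyloxy)-4-methoxybenzaldehyde
Product: 26 (3R,4S,5S)-3-[ArI(hydroxy)methyl]-4-(2-DHB-1,3-dithian-2-yl)-5-(Men-oxy)oxolan-2-one (both carbinol epimers), via lithiated dithiane 24 (not isolated), via lactone lithium enolate 25 (not isolated)
Conditions: n-BuLi, THF, −78 → −30 °C; 22, −78 °C; 23, −78 °C; AcOH, −78 °C
Reagents that add atoms: none
Why: n-BuLi removes the C2 proton of dithiane 18 to give the sulfur-stabilised benzylic anion 24, an acyl-anion equivalent that the meta oxygen substituents do not destabilise. This soft, hindered anion adds 1,4 to butenolide 22 at C4 on the face opposite to the menthyloxy group on the adjacent C5, giving enolate 25; the C5 acetal center thus sets C4 (S). The enolate then adds to aldehyde 23 at C3 on the face away from the new bulky C4 substituent, so C3 (R) is set trans to C4 by 1,2-induction. The carbinol center is not controlled and need not be, because step 16 erases it. The closest known reaction type is the tandem conjugate addition–aldol of lithiated aryl dithioacetals with 5-alkoxyfuran-2(5H)-ones used for butyrolactone and furanoid lignans. No ring is closed; two C–C bonds and two ring stereocenters are formed in one flask. The step needs 1,4- over 1,2-addition (secured by the delocalised carbanion and the unhindered β-carbon), anti facial selectivity (secured by the bulky acetal substituent next to the reacting carbon) and enolate trapping faster than proton exchange (secured by complete deprotonation of 18 before 22 is added, low temperature and a cold acidic quench).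

Step 14
Reactants: 26 (3R,4S,5S)-3-[ArI(hydroxy)methyl]-4-(2-DHB-1,3-dithian-2-yl)-5-(Men-oxy)oxolan-2-one
Product: 27 (3R,4S,5S)-3-[ArI(hydroxy)methyl]-4-(DHB-methyl)-5-(Men-oxy)oxolan-2-one (both carbinol epimers)
Conditions: Raney Ni (W-2), EtOH/THF, rt
Reagents that add atoms: none
Why: Reductive desulfurisation of the dithioacetal on the nickel surface turns the quaternary carbon into the benzylic methylene. At room temperature benzyl ethers, the benzylic alcohol and the acetal should survive.

Step 15
Reactants: 27 (3R,4S,5S)-3-[ArI(hydroxy)methyl]-4-(DHB-methyl)-5-(Men-oxy)oxolan-2-one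
Product: 28 (2S,3S)-2-[ArI(hydroxy)methyl]-3-(DHB-methyl)butane-1,4-diol (both carbinol epimers)
Conditions: LiAlH4, THF, 0 °C → rt; H2O
Reagents that add atoms: none
Why: Hydride reduces the lactone carbonyl; the ring oxygen is thereby freed as a hemiacetal alkoxide that expels menthoxide, and the resulting aldehyde is reduced as well. Both stereocenters are untouched.

Step 16
Reactants: 28 (2S,3S)-2-[ArI(hydroxy)methyl]-3-(DHB-methyl)butane-1,4-diol
Product: 29 [(2R,3S,4S)-2-ArI-4-(DHB-methyl)oxolan-3-yl]methanol
Conditions: CSA (0.1 equiv), CH2Cl2, −20 → 0 °C, short; Et3N quench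
Reagents that add atoms: none
Why: SN1 cyclodehydration under kinetic control: the para-methoxybenzylic cation from either carbinol epimer is captured by the hydroxyl four atoms away (five-membered ring; the other primary hydroxyl could only give an oxetane). The aryl group should settle trans to the C3 substituent, which sets C2 (R). Oxygen capture is much faster than attack by the arene, so the reaction is stopped before the reversible ether can drain into the irreversible carbocycle.

Step 17
Reactants: 29 [(2R,3S,4S)-2-ArI-4-(DHB-methyl)oxolan-3-yl]methanol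
Product: 30 [(2S,3R)-2-ArV-6-{[(3S,4S,5R)-5-ArI-4-(hydroxymethyl)oxolan-3-yl]methyl}-4-methoxy-2,3-dihydro-1-benzofuran-3-yl]methanol
Conditions: Bu4NF (TBAF), THF, 0 °C → rt
Reagents that add atoms: none
Why: Fluoride-induced desilylation under non-acidic conditions, so neither benzylic ether can ionise.

Step 18
Reactants: 30 [(2S,3R)-2-ArV-6-{[(3S,4S,5R)-5-ArI-4-(hydroxymethyl)oxolan-3-yl]methyl}-4-methoxy-2,3-dihydro-1-benzofuran-3-yl]methanol
Product: 31 target: [(2S,3R)-2-(4-hydroxy-3-methoxyphenyl)-6-{[(3S,4S,5R)-5-(3-hydroxy-4-methoxyphenyl)-4-(hydroxymethyl)oxolan-3-yl]methyl}-4-methoxy-2,3-dihydro-1-benzofuran-3-yl]methanol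
Conditions: H2 (1 atm), Pd/C, EtOAc/EtOH, rt, stopped as soon as both ethers are gone
Reagents that add atoms: none
Why: Hydrogenolysis of the two primary benzyl aryl ethers, which cleave much faster than the hindered secondary benzylic C–O bonds held in the two rings.

## Compound list

1 | 3-bromo-5-methoxyphenol | COc1cc(O)cc(Br)c1 | starting material
2 | 1-bromo-3-methoxy-5-(methoxymethoxy)benzene | COCOc1cc(OC)cc(Br)c1 | intermediate
3 | [4-bromo-2-methoxy-6-(methoxymethoxy)phenyl]lithium | [Li]c1c(OC)cc(Br)cc1OCOC | intermediate (not isolated)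
4 | 2-[4-bromo-2-methoxy-6-(methoxymethoxy)phenyl]ethan-1-ol | OCCc1c(OC)cc(Br)cc1OCOC | intermediate
5 | [4-bromo-2-methoxy-6-(methoxymethoxy)phenyl]acetic acid | OC(=O)Cc1c(OC)cc(Br)cc1OCOC | intermediate
6 | (4S)-4-benzyl-1,3-oxazolidin-2-one | O=C1N[C@@H](Cc2ccccc2)CO1 | starting material
7 | mixed anhydride of 5 with pivalic acid | CC(C)(C)C(=O)OC(=O)Cc1c(OC)cc(Br)cc1OCOC | intermediate (not isolated)
8 | (4S)-4-benzyl-3-{[4-bromo-2-methoxy-6-(methoxymethoxy)phenyl]acetyl}-1,3-oxazolidin-2-one | O=C(Cc1c(OC)cc(Br)cc1OCOC)N1[C@@H](Cc2ccccc2)COC1=O | intermediate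
9 | 4-(benzyloxy)-3-methoxybenzaldehyde | COc1cc(C=O)ccc1OCc1ccccc1 | starting material
10 | Z-dibutylboron enolate of 8 | COCOc1cc(Br)cc(OC)c1/C=C(\OB(CCCC)CCCC)N1[C@@H](Cc2ccccc2)COC1=O | intermediate (not isolated)
11 | (4S)-4-benzyl-3-{(2S,3S)-3-ArV-2-[4-bromo-2-methoxy-6-(methoxymethoxy)phenyl]-3-hydroxypropanoyl}-1,3-oxazolidin-2-one | O=C(N1[C@@H](Cc2ccccc2)COC1=O)[C@@H](c1c(OC)cc(Br)cc1OCOC)[C@H](O)c1ccc(OCc2ccccc2)c(OC)c1 | intermediate
12 | (1S,2R)-1-ArV-2-[4-bromo-2-methoxy-6-(methoxymethoxy)phenyl]propane-1,3-diol | OC[C@@H](c1c(OC)cc(Br)cc1OCOC)[C@H](O)c1ccc(OCc2ccccc2)c(OC)c1 | intermediate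
13 | (1S,2R)-1-ArV-2-(4-bromo-2-hydroxy-6-methoxyphenyl)propane-1,3-diol | OC[C@@H](c1c(OC)cc(Br)cc1O)[C@H](O)c1ccc(OCc2ccccc2)c(OC)c1 | intermediate (not isolated)
14 | [(2S,3R)-2-ArV-6-bromo-4-methoxy-2,3-dihydro-1-benzofuran-3-yl]methanol | Brc1cc(OC)c2c(c1)O[C@H](c1ccc(OCc3ccccc3)c(OC)c1)[C@H]2CO | intermediate
15 | (2S,3R)-2-ArV-6-bromo-3-(TBS-oxymethyl)-4-methoxy-2,3-dihydro-1-benzofuran | Brc1cc(OC)c2c(c1)O[C@H](c1ccc(OCc3ccccc3)c(OC)c1)[C@H]2CO[Si](C)(C)C(C)(C)C | intermediate
16 | 6-lithio analogue of 15 | [Li]c1cc(OC)c2c(c1)O[C@H](c1ccc(OCc3ccccc3)c(OC)c1)[C@H]2CO[Si](C)(C)C(C)(C)C | intermediate (not isolated)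
17 | (2S,3R)-2-ArV-3-(TBS-oxymethyl)-4-methoxy-2,3-dihydro-1-benzofuran-6-carbaldehyde | O=Cc1cc(OC)c2c(c1)O[C@H](c1ccc(OCc3ccccc3)c(OC)c1)[C@H]2CO[Si](C)(C)C(C)(C)C | intermediate
18 | 2-DHB-1,3-dithiane | C1CSC(SC1)c1cc(OC)c2c(c1)O[C@H](c1ccc(OCc3ccccc3)c(OC)c1)[C@H]2CO[Si](C)(C)C(C)(C)C | intermediate
19 | furan-2-carbaldehyde (furfural) | O=Cc1ccco1 | starting material
20 | 5-hydroxyfuran-2(5H)-one | OC1OC(=O)C=C1 | intermediate
21 | (+)-menthol, (1S,2R,5S)-5-methyl-2-(propan-2-yl)cyclohexan-1-ol | CC(C)[C@H]1CC[C@H](C)C[C@@H]1O | starting material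
22 | (5S)-5-(Men-oxy)furan-2(5H)-one | O=C1C=C[C@@H](O[C@H]2C[C@@H](C)CC[C@@H]2C(C)C)O1 | intermediate
23 | 3-(benzyloxy)-4-methoxybenzaldehyde | COc1ccc(C=O)cc1OCc1ccccc1 | starting material
24 | 2-lithio-2-DHB-1,3-dithiane | [Li]C1(SCCCS1)c1cc(OC)c2c(c1)O[C@H](c1ccc(OCc3ccccc3)c(OC)c1)[C@H]2CO[Si](C)(C)C(C)(C)C | intermediate (not isolated)
25 | lithium enolate of (4S,5S)-4-(2-DHB-1,3-dithian-2-yl)-5-(Men-oxy)oxolan-2-one | O1[C@H](O[C@H]2C[C@@H](C)CC[C@@H]2C(C)C)[C@@H](C2(SCCCS2)c2cc(OC)c3c(c2)O[C@H](c2ccc(OCc4ccccc4)c(OC)c2)[C@H]3CO[Si](C)(C)C(C)(C)C)C=C1O[Li] | intermediate (not isolated)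
26 | (3R,4S,5S)-3-[ArI(hydroxy)methyl]-4-(2-DHB-1,3-dithian-2-yl)-5-(Men-oxy)oxolan-2-one, carbinol as either epimer | O1[C@H](O[C@H]2C[C@@H](C)CC[C@@H]2C(C)C)[C@@H](C2(SCCCS2)c2cc(OC)c3c(c2)O[C@H](c2ccc(OCc4ccccc4)c(OC)c2)[C@H]3CO[Si](C)(C)C(C)(C)C)[C@H](C(O)c2ccc(OC)c(OCc3ccccc3)c2)C1=O | intermediate
27 | (3R,4S,5S)-3-[ArI(hydroxy)methyl]-4-(DHB-methyl)-5-(Men-oxy)oxolan-2-one, carbinol as either epimer | O1[C@H](O[C@H]2C[C@@H](C)CC[C@@H]2C(C)C)[C@@H](Cc2cc(OC)c3c(c2)O[C@H](c2ccc(OCc4ccccc4)c(OC)c2)[C@H]3CO[Si](C)(C)C(C)(C)C)[C@H](C(O)c2ccc(OC)c(OCc3ccccc3)c2)C1=O | intermediate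
28 | (2S,3S)-2-[ArI(hydroxy)methyl]-3-(DHB-methyl)butane-1,4-diol, carbinol as either epimer | OC[C@@H](Cc1cc(OC)c2c(c1)O[C@H](c1ccc(OCc3ccccc3)c(OC)c1)[C@H]2CO[Si](C)(C)C(C)(C)C)[C@H](C(O)c1ccc(OC)c(OCc2ccccc2)c1)CO | intermediate
29 | [(2R,3S,4S)-2-ArI-4-(DHB-methyl)oxolan-3-yl]methanol | COc1ccc([C@@H]2OC[C@@H](Cc3cc(OC)c4c(c3)O[C@H](c3ccc(OCc5ccccc5)c(OC)c3)[C@H]4CO[Si](C)(C)C(C)(C)C)[C@H]2CO)cc1OCc1ccccc1 | intermediate
30 | bis(benzyl ether) of the target: [(2S,3R)-2-ArV-6-{[(3S,4S,5R)-5-ArI-4-(hydroxymethyl)oxolan-3-yl]methyl}-4-methoxy-2,3-dihydro-1-benzofuran-3-yl]methanol | COc1ccc([C@@H]2OC[C@@H](Cc3cc(OC)c4c(c3)O[C@H](c3ccc(OCc5ccccc5)c(OC)c3)[C@H]4CO)[C@H]2CO)cc1OCc1ccccc1 | intermediate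
31 | [(2S,3R)-2-(4-hydroxy-3-methoxyphenyl)-6-{[(3S,4S,5R)-5-(3-hydroxy-4-methoxyphenyl)-4-(hydroxymethyl)oxolan-3-yl]methyl}-4-methoxy-2,3-dihydro-1-benzofuran-3-yl]methanol | COc1ccc([C@@H]2OC[C@@H](Cc3cc(OC)c4c(c3)O[C@H](c3ccc(O)c(OC)c3)[C@H]4CO)[C@H]2CO)cc1O | target

## Step count and least certain steps

Total step count: 18. Longest linear sequence: 16 steps (steps 1–10 and 13–18, from 1).

**Step 13 (key step).** The most likely failure is incomplete trapping of enolate 25. Proton transfer from any unreacted 18, whose C2–H is acidic, would quench the enolate. The lithium aldolate of an electron-rich benzaldehyde can also revert on warming, leaving the lactone without its C3 branch.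
Fallback (from 18 and 22, back at 26): separate the two bond formations and make the second irreversible. The conjugate addition is run alone and quenched to give (4S,5S)-4-(2-DHB-1,3-dithian-2-yl)-5-(Men-oxy)oxolan-2-one F1. F1 is deprotonated with two equivalents of LiN(iPr)2 and C-acylated with 3-(benzyloxy)-4-methoxybenzoyl chloride to give keto lactone F2 (Claisen-type acylation, trans at the acidic C3 by equilibration). Reduction of the ketone with NaBH4 or Zn(BH4)2 gives 26.

**Step 16.** The most likely failure is loss of kinetic control. The oxolane can re-ionise under the acid, and each ionisation gives the electron-rich central arene a chance to attack the cation irreversibly (six-membered carbocycle). Partial formation of the 2,3-cis ether is the second risk.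
Fallback (from 27, back at 29): avoid the cation altogether and never break the carbinol C–O bond.
- Dess–Martin oxidation of 27 gives aroyl lactone F3.
- Zn(BH4)2 reduces F3 under chelation control (zinc bridging ketone and lactone carbonyl, hydride from the face away from C4) to the single (R)-carbinol lactone F4.
- LiAlH4 gives (R)-triol F5.
- TsCl in pyridine sulfonylates only the two primary hydroxyls, giving bis-tosylate F6.
- With base the remaining secondary hydroxyl displaces the tosylate four atoms away (5-exo-tet, with retention at the carbinol carbon; the four-membered alternative does not compete), giving oxolane tosylate F7.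
- CsOAc exchanges the remaining tosylate for acetate F8, and K2CO3 in MeOH frees the alcohol, which is 29.

**Step 5.** The most likely failure is slow addition of the enolate, which carries a 2,6-disubstituted aryl group, to an electron-rich aldehyde, followed by retro-aldol on work-up. That would mean low conversion and erosion at the α-carbon.
Fallback (from 5, back at 14): close the dihydrobenzofuran through its C2–C3 bond instead.
- HCl in MeOH esterifies 5 and removes the MOM group, giving methyl (4-bromo-2-hydroxy-6-methoxyphenyl)acetate F9.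
- K2CO3 and 4-(benzyloxy)-3-methoxybenzyl chloride give ether F10.
- Diazo transfer (p-acetamidobenzenesulfonyl azide, DBU) gives diazo ester F11.
- Rh2(PTTL)4, dirhodium tetrakis[N-phthaloyl-tert-leucinate] (whichever enantiomer gives the 2S series on this substrate), inserts the carbenoid into the benzylic ether C–H to give cis ester F12.
- NaOMe epimerises C3 to trans ester F13, and LiBH4 reduces the ester to 14.

**Step 14.** The most likely failure is over-reduction on the nickel surface: hydrogenolysis of the benzyl ethers or of the benzylic alcohol, or incomplete removal of the second sulfur.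
Fallback (from 26, back at 27): replace surface hydrogenolysis by a homogeneous radical chain. Bu3SnH in excess with AIBN in refluxing toluene cleaves the two benzylic C–S bonds one after the other through stabilised benzylic radicals and leaves benzyl ethers, silyl ether, lactone and alcohol untouched. No new compound is formed on the way.

## Further compounds

F1 | step 13 | (4S,5S)-4-(2-DHB-1,3-dithian-2-yl)-5-(Men-oxy)oxolan-2-one | O1[C@H](O[C@H]2C[C@@H](C)CC[C@@H]2C(C)C)[C@@H](C2(SCCCS2)c2cc(OC)c3c(c2)O[C@H](c2ccc(OCc4ccccc4)c(OC)c2)[C@H]3CO[Si](C)(C)C(C)(C)C)CC1=O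
F2 | step 13 | (3R,4S,5S)-3-[3-(benzyloxy)-4-methoxybenzoyl]-4-(2-DHB-1,3-dithian-2-yl)-5-(Men-oxy)oxolan-2-one | O1[C@H](O[C@H]2C[C@@H](C)CC[C@@H]2C(C)C)[C@@H](C2(SCCCS2)c2cc(OC)c3c(c2)O[C@H](c2ccc(OCc4ccccc4)c(OC)c2)[C@H]3CO[Si](C)(C)C(C)(C)C)[C@H](C(=O)c2ccc(OC)c(OCc3ccccc3)c2)C1=O
F3 | step 16 | (3R,4S,5S)-3-[3-(benzyloxy)-4-methoxybenzoyl]-4-(DHB-methyl)-5-(Men-oxy)oxolan-2-one | O1[C@H](O[C@H]2C[C@@H](C)CC[C@@H]2C(C)C)[C@@H](Cc2cc(OC)c3c(c2)O[C@H](c2ccc(OCc4ccccc4)c(OC)c2)[C@H]3CO[Si](C)(C)C(C)(C)C)[C@H](C(=O)c2ccc(OC)c(OCc3ccccc3)c2)C1=O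
F4 | step 16 | (3R,4S,5S)-3-[(R)-ArI(hydroxy)methyl]-4-(DHB-methyl)-5-(Men-oxy)oxolan-2-one | O1[C@H](O[C@H]2C[C@@H](C)CC[C@@H]2C(C)C)[C@@H](Cc2cc(OC)c3c(c2)O[C@H](c2ccc(OCc4ccccc4)c(OC)c2)[C@H]3CO[Si](C)(C)C(C)(C)C)[C@H]([C@@H](O)c2ccc(OC)c(OCc3ccccc3)c2)C1=O
F5 | step 16 | (2S,3S)-2-[(R)-ArI(hydroxy)methyl]-3-(DHB-methyl)butane-1,4-diol | OC[C@@H](Cc1cc(OC)c2c(c1)O[C@H](c1ccc(OCc3ccccc3)c(OC)c1)[C@H]2CO[Si](C)(C)C(C)(C)C)[C@H]([C@@H](O)c1ccc(OC)c(OCc2ccccc2)c1)CO
F6 | step 16 | 1,4-bis(4-methylbenzenesulfonate) of F5 | Cc1ccc(cc1)S(=O)(=O)OC[C@@H](Cc1cc(OC)c2c(c1)O[C@H](c1ccc(OCc3ccccc3)c(OC)c1)[C@H]2CO[Si](C)(C)C(C)(C)C)[C@H]([C@@H](O)c1ccc(OC)c(OCc2ccccc2)c1)COS(=O)(=O)c1ccc(C)cc1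
F7 | step 16 | [(2R,3S,4S)-2-ArI-4-(DHB-methyl)oxolan-3-yl]methyl 4-methylbenzenesulfonate | COc1ccc([C@@H]2OC[C@@H](Cc3cc(OC)c4c(c3)O[C@H](c3ccc(OCc5ccccc5)c(OC)c3)[C@H]4CO[Si](C)(C)C(C)(C)C)[C@H]2COS(=O)(=O)c2ccc(C)cc2)cc1OCc1ccccc1
F8 | step 16 | [(2R,3S,4S)-2-ArI-4-(DHB-methyl)oxolan-3-yl]methyl acetate | COc1ccc([C@@H]2OC[C@@H](Cc3cc(OC)c4c(c3)O[C@H](c3ccc(OCc5ccccc5)c(OC)c3)[C@H]4CO[Si](C)(C)C(C)(C)C)[C@H]2COC(C)=O)cc1OCc1ccccc1
F9 | step 5 | methyl (4-bromo-2-hydroxy-6-methoxyphenyl)acetate | COC(=O)Cc1c(O)cc(Br)cc1OC
F10 | step 5 | methyl [2-(ArV-methoxy)-4-bromo-6-methoxyphenyl]acetate | COC(=O)Cc1c(OC)cc(Br)cc1OCc1ccc(OCc2ccccc2)c(OC)c1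
F11 | step 5 | methyl 2-[2-(ArV-methoxy)-4-bromo-6-methoxyphenyl]-2-diazoacetate (same structure as A4) | COC(=O)C(=[N+]=[N-])c1c(OC)cc(Br)cc1OCc1ccc(OCc2ccccc2)c(OC)c1
F12 | step 5 | methyl (2S,3R)-2-ArV-6-bromo-4-methoxy-2,3-dihydro-1-benzofuran-3-carboxylate (cis) | Brc1cc(OC)c2c(c1)O[C@H](c1ccc(OCc3ccccc3)c(OC)c1)[C@@H]2C(=O)OC
F13 | step 5 | methyl (2S,3S)-2-ArV-6-bromo-4-methoxy-2,3-dihydro-1-benzofuran-3-carboxylate (trans, same structure as A5) | Brc1cc(OC)c2c(c1)O[C@H](c1ccc(OCc3ccccc3)c(OC)c1)[C@H]2C(=O)OC
F0 | step 14 | none | none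
A1 | alternative 1 | 3-{[(3S,4S,5R)-4-[(benzyloxy)methyl]-5-ArI-oxolan-3-yl]methyl}cyclobut-2-en-1-one | COc1ccc([C@@H]2OC[C@@H](CC3=CC(=O)C3)[C@H]2COCc2ccccc2)cc1OCc1ccccc1
A2 | alternative 1 | {[(3R,4R)-3-[(benzyloxy)methyl]-4-ArV-4-[(triethylsilyl)oxy]but-1-yn-1-yl]oxy}tri(propan-2-yl)silane | CC(C)[Si](C(C)C)(C(C)C)OC#C[C@H](COCc1ccccc1)[C@@H](O[Si](CC)(CC)CC)c1ccc(OCc2ccccc2)c(OC)c1
A3 | alternative 1 | pentasubstituted phenol: free hydroxyl at the future C7a, triisopropylsilyl ether at the future C4, the C3–C2 side chain between them and the oxolanylmethyl group para to that chain | COc1ccc([C@@H]2OC[C@@H](Cc3cc(O[Si](C(C)C)(C(C)C)C(C)C)c(c(O)c3)[C@H](COCc3ccccc3)[C@@H](O[Si](CC)(CC)CC)c3ccc(OCc4ccccc4)c(OC)c3)[C@H]2COCc2ccccc2)cc1OCc1ccccc1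
A4 | alternative 2 | methyl 2-[2-(ArV-methoxy)-4-bromo-6-methoxyphenyl]-2-diazoacetate | COC(=O)C(=[N+]=[N-])c1c(OC)cc(Br)cc1OCc1ccc(OCc2ccccc2)c(OC)c1
A5 | alternative 2 | methyl (2S,3S)-2-ArV-6-bromo-4-methoxy-2,3-dihydro-1-benzofuran-3-carboxylate (trans) | Brc1cc(OC)c2c(c1)O[C@H](c1ccc(OCc3ccccc3)c(OC)c1)[C@H]2C(=O)OC
A6 | alternative 3 | tert-butyl{[(3S)-3-ArI-2-iodo-3-(prop-2-en-1-yloxy)propyl]oxy}dimethylsilane (iodide carbon as either epimer) | COc1ccc([C@H](OCC=C)C(I)CO[Si](C)(C)C(C)(C)C)cc1OCc1ccccc1
A7 | alternative 3 | bromo(DHB)zinc | Br[Zn]c1cc(OC)c2c(c1)O[C@H](c1ccc(OCc3ccccc3)c(OC)c1)[C@H]2CO[Si](C)(C)C(C)(C)C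
A8 | alternative 3 | fully protected target (two benzyl ethers, two TBS ethers) | COc1ccc([C@@H]2OC[C@@H](Cc3cc(OC)c4c(c3)O[C@H](c3ccc(OCc5ccccc5)c(OC)c3)[C@H]4CO[Si](C)(C)C(C)(C)C)[C@H]2CO[Si](C)(C)C(C)(C)C)cc1OCc1ccccc1
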